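**Plan**
- Retrosynthesis: the benzyl ethers on O5 and O8 come off last; ring C is cut at C4–C4a (Friedel–Crafts acylation), then at O1–C2 (aryl vinyl ether), and C2–C3 is cut back to a methoxyacetate and the ring B acid chloride.
- Forward: C2–C3 by Claisen-type acylation, enol triflate, O1–C2 by substitution with the ring A phenoxide, ester hydrolysis, closure of ring C through C4–C4a, hydrogenolysis.
- Enabling feature: on ring A, C8 carries oxygen, so C4a is the only unsubstituted carbon ortho to O1. It is also ortho to the C5 oxygen and para to the C7 methoxy group, so the tethered acyl group can attack only there, and the 5,7,8-oxygenation pattern is fixed when O1–C2 is made.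
- The ring A phenol comes from o-vanillin by para-hydroxylation, benzylation and aldehyde-to-phenol oxidation.
- The target has no stereocenter; the alkene geometry of the acyclic precursor is the only stereo-element and equilibrates under the acidic ring closure.

Key step: step 8

Remark: acid chloride 8 is treated as purchasable. Single alkene isomers are drawn for 10–13, but a mixture of geometric isomers would serve equally because the geometry is corrected in step 8.

**Step 1**
Reactants: 1 o-vanillin (2-hydroxy-3-methoxybenzaldehyde)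
Product: 3 2,5-dihydroxy-3-methoxybenzaldehyde, via potassium aryl sulfate 2 (not isolated)
Conditions: K2S2O8, aq KOH, 0 → 20 °C; then HCl, 70 °C
Reagents that add atoms: potassium peroxodisulfate, [K+].[K+].[O-]S(=O)(=O)OOS(=O)(=O)[O-]
Why: Elbs persulfate oxidation: the phenoxide attacks the peroxide oxygen through its para carbon, both ortho positions being substituted, and acid hydrolysis of the aryl sulfate should release the hydroquinone.

**Step 2**
Reactants: 3 2,5-dihydroxy-3-methoxybenzaldehyde
Product: 4 2,5-bis(benzyloxy)-3-methoxybenzaldehyde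
Conditions: BnBr, K2CO3, DMF, 60 °C, N2
Reagents that add atoms: benzyl bromide, BrCc1ccccc1
Why: Williamson ether synthesis: both phenoxides should be alkylated by the SN2-reactive benzyl bromide, the hydrogen-bonded 2-OH needing the mild heating.

**Step 3**
Reactants: 4 2,5-bis(benzyloxy)-3-methoxybenzaldehyde
Product: 6 2,5-bis(benzyloxy)-3-methoxyphenol, via aryl formate 5 (not isolated)
Conditions: mCPBA, CH2Cl2, 0 °C → rt; aq NaHCO3 wash; then K2CO3 (cat.), MeOH, rt
Reagents that add atoms: 3-chloroperoxybenzoic acid (mCPBA), O=C(OO)c1cccc(Cl)c1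
Why: Baeyer–Villiger (Dakin-type) oxidation: the electron-rich aryl group with its ortho alkoxy substituent should migrate in the Criegee intermediate to give the aryl formate, which methanolysis cleaves to the phenol while the benzyl ethers stay inert.

**Step 4**
Reactants: 7 methyl methoxyacetate; 8 2,3,4-trimethoxybenzoyl chloride
Product: 9 methyl 2-methoxy-3-oxo-3-(2,3,4-trimethoxyphenyl)propanoate (racemic)
Conditions: 7 (2 equiv), LiN(iPr)2 (2 equiv), THF, −78 °C; then 8 (1 equiv), −78 → 0 °C; 1 M HCl quench
Reagents that add atoms: none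
Why: Crossed Claisen acylation: the lithium enolate of 7 attacks the acid chloride, and the second equivalent of enolate deprotonates the more acidic β-keto ester so that it is not acylated again.

**Step 5**
Reactants: 9 methyl 2-methoxy-3-oxo-3-(2,3,4-trimethoxyphenyl)propanoate
Product: 10 methyl (E)-2-methoxy-3-(2,3,4-trimethoxyphenyl)-3-{[(trifluoromethyl)sulfonyl]oxy}acrylate (triflate cis to the ester)
Conditions: NaH, Et2O, 0 °C; then (CF3SO2)2O, 0 °C
Reagents that add atoms: trifluoromethanesulfonic anhydride, O=S(=O)(OS(=O)(=O)C(F)(F)F)C(F)(F)F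
Why: O-sulfonylation of a β-keto ester enolate: the hard sulfonyl electrophile should react at oxygen of the chelated sodium enolate, which places the triflate cis to the ester.

**Step 6**
Reactants: 6 2,5-bis(benzyloxy)-3-methoxyphenol; 10 enol triflate
Product: 11 methyl (E)-3-[2,5-bis(benzyloxy)-3-methoxyphenoxy]-2-methoxy-3-(2,3,4-trimethoxyphenyl)acrylate (aryloxy group cis to the ester)
Conditions: Cs2CO3, DMF, rt → 50 °C
Reagents that add atoms: none
Why: Nucleophilic vinylic substitution by addition–elimination: the phenoxide should add to the β-carbon, activated by the ester and the triflate, and triflate then leaves from the ester enolate, normally with retention of geometry.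

**Step 7**
Reactants: 11 methyl ester
Product: 12 (E)-3-[2,5-bis(benzyloxy)-3-methoxyphenoxy]-2-methoxy-3-(2,3,4-trimethoxyphenyl)acrylic acid (carboxyl cis to the aryloxy group)
Conditions: LiOH·H2O, THF/MeOH/H2O, rt → 40 °C; then 1 M HCl to pH 3, 0 °C
Reagents that add atoms: lithium hydroxide, [Li+].[OH-]
Why: Saponification of a methyl ester: hydroxide should attack the ester carbonyl in preference to the hindered, donor-substituted β-carbon, and cold, brief acidification spares the aryl enol ether.

**Step 8**
Reactants: 12 acrylic acid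
Product: 14 5,8-bis(benzyloxy)-3,7-dimethoxy-2-(2,3,4-trimethoxyphenyl)-4H-chromen-4-one, via mixed trifluoroacetic anhydride 13 (not isolated)
Conditions: (CF3CO)2O (1.5 equiv), CH2Cl2, 0 °C → rt
Reagents that add atoms: none
Why: Trifluoroacetic anhydride converts the acid into mixed anhydride 13, an acylium equivalent whose acyl carbon is attacked by C4a of ring A, and loss of the C4a proton restores aromaticity and completes the pyranone. The closest known reaction type is the intramolecular Friedel–Crafts acylation by which 3-aryloxyacrylic acids are closed to chromones and 2-aryloxybenzoic acids to xanthones. Ring C forms by a 6-exo-trig closure at the acyl carbon, creating the C4–C4a bond and no stereocenter. Regioselectivity among the ring A carbons comes from the tether: of the two carbons ortho to O1, C8 bears a benzyloxy group, so only C4a can be reached (C6 cannot), and C4a is activated by O1 and the C5 benzyloxy group (ortho) and by the C7 methoxy group (para). Closure onto C6' of ring B would need the Z acid and would give a strained indenone at a carbon activated by one methoxy group only; the push–pull alkene equilibrates in the acidic medium, so material should drain through the E acid into the chromone. The medium is anhydrous and only CF3CO2H is generated, which should leave the benzyl ethers and the aryl enol ether intact.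

**Step 9**
Reactants: 14 5,8-bis(benzyloxy)-3,7-dimethoxy-2-(2,3,4-trimethoxyphenyl)-4H-chromen-4-one
Product: 15 5,8-dihydroxy-3,7,2',3',4'-pentamethoxyflavone
Conditions: H2 (1 atm), 10% Pd/C, EtOAc/MeOH, rt; filtration and evaporation under argon
Reagents that add atoms: none
Why: Catalytic hydrogenolysis of benzyl aryl ethers: the benzylic C–O bonds should be cleaved under neutral conditions that leave the methyl ethers and the chromone untouched, and exclusion of air protects the 5,8-hydroquinone from oxidation.

**Compound list**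
1 | o-vanillin (2-hydroxy-3-methoxybenzaldehyde) | COc1cccc(C=O)c1O | starting material
2 | potassium 3-formyl-4-hydroxy-5-methoxyphenyl sulfate | COc1cc(OS(=O)(=O)[O-])cc(C=O)c1O.[K+] | intermediate
3 | 2,5-dihydroxy-3-methoxybenzaldehyde | COc1cc(O)cc(C=O)c1O | intermediate
4 | 2,5-bis(benzyloxy)-3-methoxybenzaldehyde | COc1cc(OCc2ccccc2)cc(C=O)c1OCc1ccccc1 | intermediate
5 | 2,5-bis(benzyloxy)-3-methoxyphenyl formate | COc1cc(OCc2ccccc2)cc(OC=O)c1OCc1ccccc1 | intermediate
6 | 2,5-bis(benzyloxy)-3-methoxyphenol | COc1cc(OCc2ccccc2)cc(O)c1OCc1ccccc1 | intermediate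
7 | methyl methoxyacetate | COCC(=O)OC | starting material
8 | 2,3,4-trimethoxybenzoyl chloride | COc1ccc(C(Cl)=O)c(OC)c1OC | starting material
9 | methyl 2-methoxy-3-oxo-3-(2,3,4-trimethoxyphenyl)propanoate (racemic) | COC(C(=O)OC)C(=O)c1ccc(OC)c(OC)c1OC | intermediate
10 | methyl (E)-2-methoxy-3-(2,3,4-trimethoxyphenyl)-3-{[(trifluoromethyl)sulfonyl]oxy}acrylate | CO/C(C(=O)OC)=C(\c1ccc(OC)c(OC)c1OC)OS(=O)(=O)C(F)(F)F | intermediate
11 | methyl (E)-3-[2,5-bis(benzyloxy)-3-methoxyphenoxy]-2-methoxy-3-(2,3,4-trimethoxyphenyl)acrylate | CO/C(C(=O)OC)=C(\c1ccc(OC)c(OC)c1OC)Oc1cc(OCc2ccccc2)cc(OC)c1OCc1ccccc1 | intermediate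
12 | (E)-3-[2,5-bis(benzyloxy)-3-methoxyphenoxy]-2-methoxy-3-(2,3,4-trimethoxyphenyl)acrylic acid | CO/C(C(=O)O)=C(\c1ccc(OC)c(OC)c1OC)Oc1cc(OCc2ccccc2)cc(OC)c1OCc1ccccc1 | intermediate
13 | (E)-3-[2,5-bis(benzyloxy)-3-methoxyphenoxy]-2-methoxy-3-(2,3,4-trimethoxyphenyl)acrylic trifluoroacetic anhydride | CO/C(C(=O)OC(=O)C(F)(F)F)=C(\c1ccc(OC)c(OC)c1OC)Oc1cc(OCc2ccccc2)cc(OC)c1OCc1ccccc1 | intermediate
14 | 5,8-bis(benzyloxy)-3,7-dimethoxy-2-(2,3,4-trimethoxyphenyl)-4H-chromen-4-one | COc1ccc(-c2oc3c(OCc4ccccc4)c(OC)cc(OCc4ccccc4)c3c(=O)c2OC)c(OC)c1OC | intermediate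
15 | 5,8-dihydroxy-3,7,2',3',4'-pentamethoxyflavone | COc1ccc(-c2oc3c(O)c(OC)cc(O)c3c(=O)c2OC)c(OC)c1OC | target

**Totals**
Total step count: 9. Longest linear sequence: 7 steps (1 → 3 → 4 → 6 → 11 → 12 → 14 → 15); the side branch 7 + 8 → 9 → 10 has 2 steps.

**Steps most likely to fail**

Step 6. The phenoxide may add too slowly to the tetrasubstituted alkene, whose β-carbon is enriched by the α-methoxy group, or it may attack sulfur of the triflate and transfer the sulfonyl group instead of substituting at carbon. The fallback sets out from phenol 6 and returns at ester 11. It makes the C–O bond at a saturated benzylic carbon and creates the alkene afterwards. Darzens condensation of purchased 2,3,4-trimethoxybenzaldehyde with methyl chloroacetate (NaOMe, MeOH, −10 °C → rt) would give methyl trans-3-(2,3,4-trimethoxyphenyl)oxirane-2-carboxylate F1. The phenoxide of 6 (K2CO3, DMF, 60 °C) should open the epoxide at the benzylic carbon, where the electron-rich aryl group supports positive charge, to give methyl 3-[2,5-bis(benzyloxy)-3-methoxyphenoxy]-2-hydroxy-3-(2,3,4-trimethoxyphenyl)propanoate F2 (any diastereomer mixture is acceptable). Dess–Martin oxidation would give methyl 3-[2,5-bis(benzyloxy)-3-methoxyphenoxy]-2-oxo-3-(2,3,4-trimethoxyphenyl)propanoate F3. O-methylation of its enolate (K2CO3, Me2SO4, acetone) would deliver 11 as a mixture of alkene isomers, which converge in step 8.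

Step 8. The push–pull mixed anhydride may be too weak an electrophile, and the stronger acid then needed may cleave or migrate the benzyl groups; partial closure through the Z isomer onto ring B is a further diversion. The fallback sets out from 3 and returns at 15. It replaces the benzyl ethers by isopropyl ethers, which tolerate strong protic acid better. Alkylation of 3 with 2-bromopropane (K2CO3, DMF, 70 °C) would give 2,5-diisopropoxy-3-methoxybenzaldehyde F4. Baeyer–Villiger oxidation with mCPBA would give 2,5-diisopropoxy-3-methoxyphenyl formate F5, and methanolysis 2,5-diisopropoxy-3-methoxyphenol F6. Substitution of triflate 10 as in step 6 would give methyl (E)-3-(2,5-diisopropoxy-3-methoxyphenoxy)-2-methoxy-3-(2,3,4-trimethoxyphenyl)acrylate F7, and saponification (E)-3-(2,5-diisopropoxy-3-methoxyphenoxy)-2-methoxy-3-(2,3,4-trimethoxyphenyl)acrylic acid F8. Ring closure in P2O5/MeSO3H at rt would give 5,8-diisopropoxy-3,7-dimethoxy-2-(2,3,4-trimethoxyphenyl)-4H-chromen-4-one F9. BCl3 in CH2Cl2 (−78 → 0 °C) should then remove both isopropyl ethers without touching the methyl ethers, giving 15.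

Step 1. Conversion may stay low, and the hydroquinone formed may be over-oxidised to quinone and polymeric material in the alkaline persulfate medium. The fallback sets out from 1 and returns at 4. It introduces the C5 oxygen through a halide. Bromination para to the phenol (Br2, NaOAc, AcOH) would give 5-bromo-2-hydroxy-3-methoxybenzaldehyde F10, and benzylation (BnBr, K2CO3, DMF) 2-(benzyloxy)-5-bromo-3-methoxybenzaldehyde F11. Miyaura borylation (bis(pinacolato)diboron, PdCl2(dppf), KOAc, dioxane, 90 °C) would give 2-(benzyloxy)-3-methoxy-5-(4,4,5,5-tetramethyl-1,3,2-dioxaborolan-2-yl)benzaldehyde F12. Oxidation of the C–B bond (NaBO3·4H2O, THF/H2O, rt) would give 2-(benzyloxy)-5-hydroxy-3-methoxybenzaldehyde F13, and a second benzylation gives 4.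

**Further compounds**
F1 | step 6 | methyl trans-3-(2,3,4-trimethoxyphenyl)oxirane-2-carboxylate (racemic, one enantiomer drawn) | COC(=O)[C@H]1O[C@@H]1c1ccc(OC)c(OC)c1OC
F2 | step 6 | methyl 3-[2,5-bis(benzyloxy)-3-methoxyphenoxy]-2-hydroxy-3-(2,3,4-trimethoxyphenyl)propanoate (diastereomer mixture) | COC(=O)C(O)C(Oc1cc(OCc2ccccc2)cc(OC)c1OCc1ccccc1)c1ccc(OC)c(OC)c1OC
F3 | step 6 | methyl 3-[2,5-bis(benzyloxy)-3-methoxyphenoxy]-2-oxo-3-(2,3,4-trimethoxyphenyl)propanoate | COC(=O)C(=O)C(Oc1cc(OCc2ccccc2)cc(OC)c1OCc1ccccc1)c1ccc(OC)c(OC)c1OC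
F4 | step 8 | 2,5-diisopropoxy-3-methoxybenzaldehyde | COc1cc(OC(C)C)cc(C=O)c1OC(C)C
F5 | step 8 | 2,5-diisopropoxy-3-methoxyphenyl formate | COc1cc(OC(C)C)cc(OC=O)c1OC(C)C
F6 | step 8 | 2,5-diisopropoxy-3-methoxyphenol | COc1cc(OC(C)C)cc(O)c1OC(C)C
F7 | step 8 | methyl (E)-3-(2,5-diisopropoxy-3-methoxyphenoxy)-2-methoxy-3-(2,3,4-trimethoxyphenyl)acrylate | CO/C(C(=O)OC)=C(\c1ccc(OC)c(OC)c1OC)Oc1cc(OC(C)C)cc(OC)c1OC(C)C
F8 | step 8 | (E)-3-(2,5-diisopropoxy-3-methoxyphenoxy)-2-methoxy-3-(2,3,4-trimethoxyphenyl)acrylic acid | CO/C(C(=O)O)=C(\c1ccc(OC)c(OC)c1OC)Oc1cc(OC(C)C)cc(OC)c1OC(C)C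
F9 | step 8 | 5,8-diisopropoxy-3,7-dimethoxy-2-(2,3,4-trimethoxyphenyl)-4H-chromen-4-one | COc1ccc(-c2oc3c(OC(C)C)c(OC)cc(OC(C)C)c3c(=O)c2OC)c(OC)c1OC
F10 | step 1 | 5-bromo-2-hydroxy-3-methoxybenzaldehyde | COc1cc(Br)cc(C=O)c1O
F11 | step 1 | 2-(benzyloxy)-5-bromo-3-methoxybenzaldehyde | COc1cc(Br)cc(C=O)c1OCc1ccccc1
F12 | step 1 | 2-(benzyloxy)-3-methoxy-5-(4,4,5,5-tetramethyl-1,3,2-dioxaborolan-2-yl)benzaldehyde | COc1cc(B2OC(C)(C)C(C)(C)O2)cc(C=O)c1OCc1ccccc1
F13 | step 1 | 2-(benzyloxy)-5-hydroxy-3-methoxybenzaldehyde | COc1cc(O)cc(C=O)c1OCc1ccccc1
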